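**Plan**

- Retrosynthesis: cut the C4'–CH3 bond (methyl for triflate), then both aryl O–C bonds of the dioxane (o-quinone of ring A plus the C1'=C5' bond of a guaiadienyl triflate), then ring B at C5–C6 and C7=C8 (C6–C7 leaves as a two-carbon ketene equivalent), then the C9–aryl bond.
- This leaves a tricyclic C/D/E ketone, an aryl bromide, ethoxyethyne and a cycloheptane-fused cyclopentenone.
- Forward ring order: E (asymmetric conjugate addition), D (Michael/aldol annulation, cis hydrogenation), C (C13 alkylation, Nozaki–Hiyama–Kishi closure, C14 methylation), C9 arylation, B (key annulation), dioxane ([4+2]). Guaiane: six-ring of (S)-carvone, seven-ring by diazoacetate ring expansion, five-ring by Negishi coupling and Dieckmann closure.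
- Stereochemistry: C20 from the chiral copper catalyst, C17 from a chiral amine, C18 from hydrogenation, C13, C14 and C9 from substrate-controlled alkylation/arylation anti to the neighbouring axial group; C7' from (S)-carvone, C10' from an ene-reductase; C1' and C5' from cycloaddition anti to the C10' methyl.
- Enabling feature: the C8 ketone lies between the quaternary C9 and C14 (non-enolisable, and ring B cannot aromatise) and is 1,4 to C5–H of ring A, which is para to the C2 oxygen; a two-carbon unit can therefore be stitched between C8 and C5.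

Key step: step 18

Remark: positions are named by triterpenoid numbering (C1–C30) for the pentacycle and by primed guaiane numbering (C1'–C15') for the sesquiterpene; α/β follow the usual triterpenoid drawing.

**Route**

Step 1
Reactants: 1 methyl 3-oxocyclohex-1-ene-1-carboxylate
Product: 2 methyl (1R)-1-methyl-3-oxocyclohexane-1-carboxylate
Conditions: Me2Zn, Cu(OTf)2 (5 mol %), chiral sulfonate-bearing N-mesityl-4,5-diphenylimidazolinium carbene precursor (5 mol %, the enantiomer that gives the R product), t-BuOMe, −30 °C; aq. NH4Cl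
Reagents that add atoms: dimethylzinc, C[Zn]C
Why: Copper-catalysed enantioselective conjugate addition of a methylzinc nucleophile to the β-carbon of a cyclic γ-keto ester; the chiral carbene ligand selects the enone face and sets the quaternary C20.

Step 2
Reactants: 2 methyl (1R)-1-methyl-3-oxocyclohexane-1-carboxylate
Product: 3 methyl (1R)-1,4-dimethyl-3-oxocyclohexane-1-carboxylate (both C4 epimers)
Conditions: LDA, THF, −78 °C; MeI, −78 → 0 °C
Reagents that add atoms: iodomethane, CI
Why: Kinetic deprotonation occurs at C17, the α-carbon remote from the quaternary C20, and that enolate is methylated; the C17 configuration is re-set in step 3.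

Step 3
Reactants: 3 methyl (1R)-1,4-dimethyl-3-oxocyclohexane-1-carboxylate; 4 pent-1-en-3-one
Product: 6 methyl (1R,4R)-1,4-dimethyl-3-oxo-4-(3-oxopentyl)cyclohexane-1-carboxylate, via imine 5 (not isolated)
Conditions: (S)-1-phenylethylamine, TsOH (cat.), toluene, reflux (Dean–Stark); then 4, THF, 40 °C; then 10% aq. AcOH, 25 °C
Reagents that add atoms: water, O
Why: Michael addition of the more substituted secondary enamine tautomer of the imine through a compact aza-ene-like transition state; by analogy with 2-methylcyclohexanone the (S)-phenylethyl group should direct the vinyl ketone to the face that makes C17 (R), and hydrolysis returns the amine.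

Step 4
Reactants: 6 methyl (1R,4R)-1,4-dimethyl-3-oxo-4-(3-oxopentyl)cyclohexane-1-carboxylate
Product: 7 methyl (2R,4aR)-2,4a,8-trimethyl-7-oxo-1,2,3,4,4a,5,6,7-octahydronaphthalene-2-carboxylate (D/E enone: C14 ketone and C13=C18)
Conditions: NaOMe, MeOH, 60 °C
Reagents that add atoms: none
Why: Intramolecular aldol condensation (second half of a Robinson annulation): the ethyl ketone enolises toward C13, attacks the C18 carbonyl to close ring D and dehydrates to the conjugated enone.

Step 5
Reactants: 7 D/E enone
Product: 8 cis-fused D/E decalone (18β-H cis to 17β-methyl; C13 epimers)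
Conditions: H2 (1 atm), Pd/C, EtOH, 25 °C
Reagents that add atoms: none
Why: Heterogeneous hydrogenation of an angularly methylated octalone as a rule gives the cis-fused decalone, which places 18-H on the β face; C13 stays epimerisable.

Step 6
Reactants: 8 cis-fused D/E decalone
Product: 9 trimethylsilyl enol ether of 8 (C13=C14)
Conditions: TMSCl, Et3N, DMF, 130 °C
Reagents that add atoms: chlorotrimethylsilane, C[Si](C)(C)Cl
Why: Silylation under equilibrating conditions gives the more substituted silyl enol ether and so fixes the site of the next C–C bond.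

Step 7
Reactants: 9 trimethylsilyl enol ether; 10 methyl (2E)-4-bromo-2-methylbut-2-enoate
Product: 11 C13-alkylated decalone (13α-methyl; 13β-[(2E)-4-methoxy-3-methyl-4-oxobut-2-enyl])
Conditions: anhydrous benzyltrimethylammonium fluoride, 4 Å sieves, THF, 0 → 25 °C
Reagents that add atoms: none
Why: Fluoride unmasks the tetrasubstituted enolate regiospecifically and the allylic bromide alkylates C13 on the convex β face of the cis-decalin (anti to C19), so the chain is β and the methyl α.

Step 8
Reactants: 11 C13-alkylated decalone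
Product: 12 saturated keto diester (C9 epimers)
Conditions: H2 (1 atm), Pd/C, EtOAc, 25 °C
Reagents that add atoms: none
Why: Hydrogenation of the conjugated alkene lets the chain reach C14 later; the C9 centre formed here is erased by enolisation in step 17.

Step 9
Reactants: 12 saturated keto diester
Product: 13 C14 enol triflate (C14=C15)
Conditions: KHMDS, THF, −78 °C; PhNTf2, −78 → 0 °C
Reagents that add atoms: N-phenylbis(trifluoromethanesulfonimide), O=S(=O)(N(c1ccccc1)S(=O)(=O)C(F)(F)F)C(F)(F)F
Why: The ketone, more acidic than the ester, can only enolise toward C15 (C13 is quaternary) and the potassium enolate is O-triflated.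

Step 10
Reactants: 13 C14 enol triflate
Product: 14 aldehyde (C8 formyl)
Conditions: DIBAL-H (1.1 equiv), CH2Cl2, −78 °C; aq. Rochelle salt
Reagents that add atoms: none
Why: One equivalent of DIBAL-H at low temperature should reduce the less hindered side-chain ester to the aldehyde through its stable aluminate and leave the neopentyl-type C29 ester and the triflate intact.

Step 11
Reactants: 14 aldehyde
Product: 15 tricyclic allylic alcohol (8-hydroxy, C14=C15)
Conditions: CrCl2 (4 equiv), NiCl2 (1 mol %), DMF, 25 °C
Reagents that add atoms: none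
Why: Intramolecular Nozaki–Hiyama–Kishi reaction: the alkenylchromium species formed from the triflate adds chemoselectively to the aldehyde and closes six-membered ring C at C8–C14.

Step 12
Reactants: 15 tricyclic allylic alcohol
Product: 16 tricyclic enone (8-oxo, C14=C15)
Conditions: Dess–Martin periodinane, NaHCO3, CH2Cl2, 25 °C
Reagents that add atoms: none
Why: Dess–Martin oxidation of the secondary allylic alcohol gives the enone without touching the esters.

Step 13
Reactants: 16 tricyclic enone
Product: 17 triethylsilyl enol ether (C8=C14)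
Conditions: Et3SiH, RhCl(PPh3)3 (2 mol %), toluene, 60 °C
Reagents that add atoms: triethylsilane, CC[SiH](CC)CC
Why: Rhodium-catalysed 1,4-hydrosilylation of the s-cis enone puts hydride on C15 and silicon on oxygen, defining the C8–C14 enolate that base could not select (C9 is also enolisable).

Step 14
Reactants: 17 triethylsilyl enol ether
Product: 18 tricyclic C/D/E ketone (8-oxo; 13α,14β,17β-trimethyl; 18β-H; 20α-CO2Me; C9 epimers)
Conditions: anhydrous benzyltrimethylammonium fluoride, MeI (excess), 4 Å sieves, THF, −20 → 25 °C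
Reagents that add atoms: iodomethane, CI
Why: Fluoride releases the ring-fusion enolate, which is methylated at C14 anti to the pseudoaxial 13α-methyl on the adjacent carbon, giving the 14β-methyl and the trans C/D fusion.

Step 15
Reactants: 19 2-methoxy-6-methylphenol
Product: 20 4-bromo-2-methoxy-6-methylphenol
Conditions: NBS, MeCN, 0 °C
Reagents that add atoms: N-bromosuccinimide, O=C1CCC(=O)N1Br
Why: Electrophilic bromination para to the free hydroxyl, the strongest director.

Step 16
Reactants: 20 4-bromo-2-methoxy-6-methylphenol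
Product: 21 5-bromo-1,2-dimethoxy-3-methylbenzene
Conditions: MeI, K2CO3, acetone, reflux
Reagents that add atoms: iodomethane, CI
Why: Williamson O-methylation of the phenol.

Step 17
Reactants: 18 tricyclic C/D/E ketone; 21 5-bromo-1,2-dimethoxy-3-methylbenzene
Product: 22 9α-(3,4-dimethoxy-5-methylphenyl) ketone (9β-methyl)
Conditions: Pd(OAc)2 (5 mol %), P(t-Bu)3·HBF4 (10 mol %), NaOt-Bu, toluene, 90 °C
Reagents that add atoms: none
Why: Palladium-catalysed α-arylation of the only possible enolate (C9; C14 is quaternary); the aryl group is transferred to the α face, away from the axial 14β-methyl, so the aryl becomes equatorial (9α) and the methyl axial (9β).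

Step 18
Reactants: 22 9α-aryl ketone; 23 ethoxyethyne
Product: 25 methyl 2,3-dimethoxy-6-oxo-24-nor-D:A-friedooleana-1,3,5(10),7-tetraen-29-oate (6-oxopristimerol dimethyl ether), via ethoxyethynyl carbinol 24 (not isolated)
Conditions: 23, n-BuLi, Et2O, −78 °C; add 22, −78 → 0 °C; cool to −78 °C, TfOH (4 equiv) in CH2Cl2, −78 → 0 °C; aq. NaHCO3
Reagents that add atoms: none
Why: Proposed new method: lithium ethoxyacetylide, a slim sp-nucleophile, should add to the C8 carbonyl (about as hindered as 2,2,6,6-tetramethylcyclohexanone, which still accepts acetylides) to form C7–C8; on acidification the ynol ether of the carbinol is protonated at C7 to a ketene-oxonium ion whose sp carbon C6 is attacked by C5 of ring A, and ionisation of the now vinylogous C8 hydroxyl with loss of ethanol leaves the C6 ketone and the C7=C8 alkene. The closest known reaction types are the acid-mediated rearrangement of ethoxyethynyl carbinols to α,β-unsaturated esters (Meyer–Schuster type) and keteniminium or acylium Friedel–Crafts cyclisations; their merger into a one-flask [4+2] annulation of an α-aryl ketone has not been shown. Ring B closes by a 6-endo electrophilic aromatic substitution at the cumulene carbon, so no alkene geometry has to be controlled, and if water intercepts the cation first the resulting unsaturated ester can still acylate C5 in the same acid. No stereocentre is created (C8 becomes trigonal) and the quaternary C9 and C14 cannot epimerise. The selectivity needed is attack at C5 and not at C1: C5 is para to the C2 methoxy, which stays coplanar and unhindered, whereas attack at C1 would force that methoxy out of conjugation against the twisted C3 methoxy. The ketone is non-enolisable and C9 is quaternary, so neither aldol side reactions nor aromatisation to a naphthalene can divert the cascade.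

Step 19
Reactants: 25 6-oxopristimerol dimethyl ether
Product: 26 methyl 2,3-dihydroxy-6-oxo-24-nor-D:A-friedooleana-1,3,5(10),7-tetraen-29-oate (6-oxopristimerol)
Conditions: BBr3 (4 equiv), CH2Cl2, −78 → 0 °C; MeOH, then H2O
Reagents that add atoms: none
Why: Lewis-acid cleavage of both aryl methyl ethers; the hindered tertiary methyl ester and the aryl ketone should survive at low temperature.

Step 20
Reactants: 27 (S)-carvone
Product: 28 (2R,5S)-2-methyl-5-(prop-1-en-2-yl)cyclohexan-1-one (cis-dihydrocarvone)
Conditions: ene-reductase (old yellow enzyme OYE1), NADP+ (cat.), glucose, glucose dehydrogenase, phosphate buffer pH 7, 30 °C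
Reagents that add atoms: none
Why: Flavin-dependent ene-reductase reduction of the enone C=C delivers hydride to C3 and a proton to C2 from enzyme-fixed faces, which should give the (2R) centre and hence the cis isomer that chemical conjugate reduction does not favour.

Step 21
Reactants: 28 cis-dihydrocarvone
Product: 29 ethyl (3R,6S)-3-methyl-2-oxo-6-(prop-1-en-2-yl)cycloheptane-1-carboxylate (C1 epimers and enol)
Conditions: ethyl diazoacetate, BF3·OEt2, Et2O, 0 → 25 °C
Reagents that add atoms: ethyl diazoacetate, CCOC(=O)C=[N+]=[N-]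
Why: Lewis-acid-promoted diazoacetate homologation (Büchner–Curtius–Schlotterbeck type) with migration of the less substituted C6 methylene, so the ester-bearing carbon enters on the side remote from the methyl and both stereocentres are kept.

Step 22
Reactants: 29 cycloheptanone β-keto ester
Product: 30 ethyl (3R,6S)-3-methyl-6-(prop-1-en-2-yl)-2-(trifluoromethylsulfonyloxy)cyclohept-1-ene-1-carboxylate
Conditions: NaH, THF, 0 °C; PhNTf2, 25 °C
Reagents that add atoms: N-phenylbis(trifluoromethanesulfonimide), O=S(=O)(N(c1ccccc1)S(=O)(=O)C(F)(F)F)C(F)(F)F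
Why: The β-keto ester is deprotonated at its doubly activated carbon and the enolate O-triflated, so the C10' stereocentre is not touched.

Step 23
Reactants: 30 enol triflate
Product: 31 ethyl (3R,6S)-2-(3-ethoxy-3-oxopropyl)-3-methyl-6-(prop-1-en-2-yl)cyclohept-1-ene-1-carboxylate
Conditions: (3-ethoxy-3-oxopropyl)zinc bromide (THF solution), Pd(PPh3)4 (5 mol %), THF, 50 °C
Reagents that add atoms: (3-ethoxy-3-oxopropyl)zinc bromide, CCOC(=O)CC[Zn]Br
Why: Negishi coupling of a β-triflyloxy enoate with a functionalised alkylzinc halide, which tolerates both esters.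

Step 24
Reactants: 31 diester
Product: 32 ethyl (4R,7S)-4-methyl-1-oxo-7-(prop-1-en-2-yl)-1,2,3,4,5,6,7,8-octahydroazulene-2-carboxylate (C2 epimers)
Conditions: KOt-Bu, THF, 0 → 25 °C; aq. NH4Cl
Reagents that add atoms: none
Why: Dieckmann condensation: the saturated ester enolate attacks the ring enoate carbonyl and closes the five-membered ring as a stabilised β-keto ester enolate, which drives the equilibrium.

Step 25
Reactants: 32 bicyclic β-keto ester
Product: 33 (4R,7S)-4-methyl-7-(prop-1-en-2-yl)-3,4,5,6,7,8-hexahydroazulen-1(2H)-one (15'-nor-guaia-1'(5'),11'-dien-4'-one)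
Conditions: LiCl, DMSO, H2O, 150 °C
Reagents that add atoms: none
Why: Krapcho dealkoxycarbonylation under neutral conditions removes the activating ester without exposing the isopropenyl group to acid.

Step 26
Reactants: 33 bicyclic enone
Product: 34 (4R,7S)-4-methyl-7-(prop-1-en-2-yl)-3,4,5,6,7,8-hexahydroazulen-1-yl trifluoromethanesulfonate (dienyl triflate, C3'=C4' and C1'=C5')
Conditions: KHMDS, THF, −78 °C; PhNTf2, −78 → −20 °C; used at once
Reagents that add atoms: N-phenylbis(trifluoromethanesulfonimide), O=S(=O)(N(c1ccccc1)S(=O)(=O)C(F)(F)F)C(F)(F)F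
Why: Kinetic deprotonation at the α'-methylene C3' and O-triflation give the cross-conjugated dienyl triflate regiospecifically; it is used cold before a [1,5]-hydrogen shift can move the diene.

Step 27
Reactants: 26 6-oxopristimerol; 34 dienyl triflate
Product: 36 dioxane adduct bearing the C4' alkenyl triflate, via o-quinone 35 (not isolated)
Conditions: Ag2O (3 equiv), MgSO4, 34 (2 equiv), CH2Cl2, 0 → 25 °C, dark
Reagents that add atoms: none
Why: Inverse-electron-demand hetero-Diels–Alder reaction of the o-quinone (O=C–C=O as the 4π unit) with the tetrasubstituted C1'=C5' bond: the triflate deactivates C3'=C4', the more electrophilic O3 (its partner O2 becomes a para-acyl-stabilised phenoxide) should bond to the remote diene terminus C1' and O2 close on C5', and approach anti to the pseudoaxial C10' methyl sets both new stereocentres.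

Step 28
Reactants: 36 dioxane adduct alkenyl triflate
Product: 37 CNP0317749.2 (target)
Conditions: MeZnCl (THF solution, 3 equiv), Pd(PPh3)4 (10 mol %), THF, 25 °C
Reagents that add atoms: methylzinc chloride, C[Zn]Cl
Why: Negishi coupling of the alkenyl triflate with a methylzinc reagent, which tolerates the ketone and ester, puts the C15' methyl on C4' and leaves the C3'=C4' alkene where the triflate was.

**Compound list**

1 | methyl 3-oxocyclohex-1-ene-1-carboxylate | COC(=O)C1=CC(=O)CCC1 | starting material
2 | methyl (1R)-1-methyl-3-oxocyclohexane-1-carboxylate | O=C1C[C@](C)(C(=O)OC)CCC1 | intermediate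
3 | methyl (1R)-1,4-dimethyl-3-oxocyclohexane-1-carboxylate (C4 epimers) | O=C1C[C@](C)(C(=O)OC)CCC1C | intermediate
4 | pent-1-en-3-one | C=CC(=O)CC | starting material
5 | (S)-1-phenylethyl imine of 3 | C[C@H](N=C1C[C@](C)(C(=O)OC)CCC1C)c1ccccc1 | intermediate
6 | methyl (1R,4R)-1,4-dimethyl-3-oxo-4-(3-oxopentyl)cyclohexane-1-carboxylate | O=C1C[C@](C)(C(=O)OC)CC[C@]1(C)CCC(=O)CC | intermediate
7 | methyl (2R,4aR)-2,4a,8-trimethyl-7-oxo-1,2,3,4,4a,5,6,7-octahydronaphthalene-2-carboxylate | O=C1C(C)=C2C[C@](C)(C(=O)OC)CC[C@]2(C)CC1 | intermediate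
8 | cis-fused D/E decalone (18β-H, C13 epimers) | O=C1C(C)[C@@H]2C[C@](C)(C(=O)OC)CC[C@]2(C)CC1 | intermediate
9 | trimethylsilyl enol ether of 8 (C13=C14) | C[Si](C)(C)OC1=C(C)[C@@H]2C[C@](C)(C(=O)OC)CC[C@]2(C)CC1 | intermediate
10 | methyl (2E)-4-bromo-2-methylbut-2-enoate | BrC/C=C(\C)C(=O)OC | starting material
11 | C13-alkylated decalone (13α-methyl, 13β-enoate chain) | O=C1[C@@](C)(C/C=C(\C)C(=O)OC)[C@@H]2C[C@](C)(C(=O)OC)CC[C@]2(C)CC1 | intermediate
12 | saturated keto diester (C9 epimers) | O=C1[C@@](C)(CCC(C)C(=O)OC)[C@@H]2C[C@](C)(C(=O)OC)CC[C@]2(C)CC1 | intermediate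
13 | C14 enol triflate | O(S(=O)(=O)C(F)(F)F)C=1[C@@](C)(CCC(C)C(=O)OC)[C@@H]2C[C@](C)(C(=O)OC)CC[C@]2(C)CC=1 | intermediate
14 | aldehyde (C8 formyl) | O(S(=O)(=O)C(F)(F)F)C=1[C@@](C)(CCC(C)C=O)[C@@H]2C[C@](C)(C(=O)OC)CC[C@]2(C)CC=1 | intermediate
15 | tricyclic allylic alcohol (8-hydroxy, C14=C15) | OC1C(C)CC[C@@]2(C)[C@@H]3C[C@](C)(C(=O)OC)CC[C@]3(C)CC=C12 | intermediate
16 | tricyclic enone (8-oxo, C14=C15) | O=C1C(C)CC[C@@]2(C)[C@@H]3C[C@](C)(C(=O)OC)CC[C@]3(C)CC=C12 | intermediate
17 | triethylsilyl enol ether (C8=C14) | CC[Si](CC)(CC)OC=1C(C)CC[C@@]2(C)[C@@H]3C[C@](C)(C(=O)OC)CC[C@]3(C)CCC=12 | intermediate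
18 | tricyclic C/D/E ketone (13α,14β,17β-trimethyl, 18β-H, C9 epimers) | O=C1C(C)CC[C@@]2(C)[C@@H]3C[C@](C)(C(=O)OC)CC[C@]3(C)CC[C@]12C | intermediate
19 | 2-methoxy-6-methylphenol | COc1cccc(C)c1O | starting material
20 | 4-bromo-2-methoxy-6-methylphenol | COc1cc(Br)cc(C)c1O | intermediate
21 | 5-bromo-1,2-dimethoxy-3-methylbenzene | COc1cc(Br)cc(C)c1OC | intermediate
22 | 9α-(3,4-dimethoxy-5-methylphenyl) ketone | O=C1[C@@](c2cc(OC)c(OC)c(C)c2)(C)CC[C@@]2(C)[C@@H]3C[C@](C)(C(=O)OC)CC[C@]3(C)CC[C@]12C | intermediate
23 | ethoxyethyne | C#COCC | starting material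
24 | 8-(ethoxyethynyl) carbinol of 22 (C8 configuration open) | CCOC#CC1(O)[C@@](c2cc(OC)c(OC)c(C)c2)(C)CC[C@@]2(C)[C@@H]3C[C@](C)(C(=O)OC)CC[C@]3(C)CC[C@]12C | intermediate
25 | 6-oxopristimerol dimethyl ether | COc1cc2c(c(C)c1OC)C(=O)C=C1[C@@]2(C)CC[C@@]2(C)[C@@H]3C[C@](C)(C(=O)OC)CC[C@]3(C)CC[C@]12C | intermediate
26 | 6-oxopristimerol | Oc1cc2c(c(C)c1O)C(=O)C=C1[C@@]2(C)CC[C@@]2(C)[C@@H]3C[C@](C)(C(=O)OC)CC[C@]3(C)CC[C@]12C | intermediate
27 | (S)-carvone | C=C(C)[C@H]1CC=C(C)C(=O)C1 | starting material
28 | (2R,5S)-2-methyl-5-(prop-1-en-2-yl)cyclohexan-1-one | C=C(C)[C@H]1CC[C@@H](C)C(=O)C1 | intermediate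
29 | ethyl (3R,6S)-3-methyl-2-oxo-6-(prop-1-en-2-yl)cycloheptane-1-carboxylate | C=C(C)[C@H]1CC[C@@H](C)C(=O)C(C1)C(=O)OCC | intermediate
30 | ethyl (3R,6S)-3-methyl-6-(prop-1-en-2-yl)-2-(trifluoromethylsulfonyloxy)cyclohept-1-ene-1-carboxylate | C=C(C)[C@H]1CC[C@@H](C)C(OS(=O)(=O)C(F)(F)F)=C(C1)C(=O)OCC | intermediate
31 | ethyl (3R,6S)-2-(3-ethoxy-3-oxopropyl)-3-methyl-6-(prop-1-en-2-yl)cyclohept-1-ene-1-carboxylate | C=C(C)[C@H]1CC[C@@H](C)C(CCC(=O)OCC)=C(C1)C(=O)OCC | intermediate
32 | ethyl (4R,7S)-4-methyl-1-oxo-7-(prop-1-en-2-yl)-1,2,3,4,5,6,7,8-octahydroazulene-2-carboxylate | C=C(C)[C@H]1CC[C@@H](C)C2=C(C1)C(=O)C(C(=O)OCC)C2 | intermediate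
33 | (4R,7S)-4-methyl-7-(prop-1-en-2-yl)-3,4,5,6,7,8-hexahydroazulen-1(2H)-one | C=C(C)[C@H]1CC[C@@H](C)C2=C(C1)C(=O)CC2 | intermediate
34 | (4R,7S)-4-methyl-7-(prop-1-en-2-yl)-3,4,5,6,7,8-hexahydroazulen-1-yl trifluoromethanesulfonate | C=C(C)[C@H]1CC[C@@H](C)C2=C(C1)C(OS(=O)(=O)C(F)(F)F)=CC2 | intermediate
35 | o-quinone of 26 (2,3,6-trioxo) | O=C1C=C2C(=C(C)C1=O)C(=O)C=C1[C@@]2(C)CC[C@@]2(C)[C@@H]3C[C@](C)(C(=O)OC)CC[C@]3(C)CC[C@]12C | intermediate
36 | dioxane adduct with C4' alkenyl triflate | C=C(C)[C@H]1CC[C@@H](C)[C@@]23CC=C(OS(=O)(=O)C(F)(F)F)[C@]2(C1)Oc1cc2c(c(C)c1O3)C(=O)C=C1[C@@]2(C)CC[C@@]2(C)[C@@H]3C[C@](C)(C(=O)OC)CC[C@]3(C)CC[C@]12C | intermediate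
37 | CNP0317749.2 | C=C(C)[C@H]1CC[C@@H](C)[C@@]23CC=C(C)[C@]2(C1)Oc1cc2c(c(C)c1O3)C(=O)C=C1[C@@]2(C)CC[C@@]2(C)[C@@H]3C[C@](C)(C(=O)OC)CC[C@]3(C)CC[C@]12C | target

**Summary and risks**

Total step count: 28. Longest linear sequence: 19 steps (steps 1–14, 17–19, 27, 28).

Steps most likely to fail:

1. Step 18 (proposed new method). The acetylide may fail to add to the doubly flanked C8 carbonyl, or the ketene-oxonium ion may be hydrated or oligomerise faster than ring A closes. The fallback separates the two bond formations with known reactions. Ketone 22 is brominated para to the C2 methoxy (NBS, MeCN) to give the C5 bromide F1. Stille coupling with tributyl(1-ethoxyvinyl)stannane (Pd(PPh3)4, CsF, dioxane, 90 °C) gives the aryl enol ether F2, which aqueous HCl hydrolyses to the C5 acetyl ketone F3. Its only enolisable position is the acetyl methyl, so KOt-Bu in t-BuOH should effect intramolecular aldol condensation onto C8 and rejoin the route at 25.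

2. Step 27. Cycloaddition may occur at the isopropenyl group or at C3'=C4', the two oxygens may add in the reverse orientation, the dienyl triflate may be too electron-poor, or it may isomerise by [1,5]-hydrogen shift before it reacts. The fallback methylates first and then uses the hydrocarbon diene. Triflate 34 is coupled with MeMgBr under Fe(acac)3 catalysis (THF/NMP, −30 °C) to give (7'S,10'R)-guaia-1'(5'),3',11'-triene F4. Catechol 26 is oxidised with Ag2O to o-quinone 35 in the presence of F4, and the cycloaddition across C1'=C5' would give 37 directly.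

3. Step 17. Reductive elimination at the enolate carbon between a quaternary centre and an axial methyl may be slow, so that reduction of 21 or O-arylation takes over. The fallback is metal-free arylation with a diaryliodonium salt. Bromide 21 is converted (n-BuLi, B(Oi-Pr)3, then aqueous acid) into (3,4-dimethoxy-5-methylphenyl)boronic acid F5. Treatment with 2-(diacetoxyiodo)-1,3,5-trimethylbenzene and BF3·OEt2, then NaOTf, gives the aryl(mesityl)iodonium triflate F6. The potassium enolate of 18 (KHMDS, THF, −78 → 25 °C) should take the less hindered aryl group from F6 on its α face and rejoin the route at 22.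

Further compounds
F1 | step 18 | C5 bromide of 22 | O=C1[C@@](c2cc(OC)c(OC)c(C)c2Br)(C)CC[C@@]2(C)[C@@H]3C[C@](C)(C(=O)OC)CC[C@]3(C)CC[C@]12C
F2 | step 18 | C5 (1-ethoxyvinyl) derivative of 22 | O=C1[C@@](c2cc(OC)c(OC)c(C)c2C(=C)OCC)(C)CC[C@@]2(C)[C@@H]3C[C@](C)(C(=O)OC)CC[C@]3(C)CC[C@]12C
F3 | step 18 | C5 acetyl derivative of 22 | O=C1[C@@](c2cc(OC)c(OC)c(C)c2C(C)=O)(C)CC[C@@]2(C)[C@@H]3C[C@](C)(C(=O)OC)CC[C@]3(C)CC[C@]12C
F4 | step 27 | (7'S,10'R)-guaia-1'(5'),3',11'-triene | C=C(C)[C@H]1CC[C@@H](C)C2=C(C1)C(C)=CC2
F5 | step 17 | (3,4-dimethoxy-5-methylphenyl)boronic acid | COc1cc(B(O)O)cc(C)c1OC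
F6 | step 17 | (3,4-dimethoxy-5-methylphenyl)(2,4,6-trimethylphenyl)iodonium trifluoromethanesulfonate | COc1cc(cc(C)c1OC)[I+]c1c(C)cc(C)cc1C.[O-]S(=O)(=O)C(F)(F)F
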